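## The problem

The target joins two flavan units. An upper 3-deoxyflavan (resorcinol-derived ring A, pyran ring C, 4-hydroxyphenyl ring B) is bonded through its C4 to C8 of a lower (−)-epigallocatechin unit (phloroglucinol-derived ring D, pyran ring F, pyrogallol ring E). There are four stereocentres: lower C2 and C3 (2R,3R, cis) and upper C2 and C4 (2S,4S, the two aryl groups cis on ring C). The lower pair lies five bonds from upper C4 and cannot be relied on to direct it. C4, once fixed, can direct C2, because the 2,4-cis chroman with both aryl groups equatorial is the more stable arrangement. The C4–C8 bond links a diarylmethine to an aromatic carbon flanked by two oxygen-bearing carbons, so it is hindered to make and, like any interflavan bond, open to cleavage by strong acid. Seven phenols (three on the easily oxidised ring E), a nucleophilic free C6–H on ring D and two benzylic C2–O1 ethers exclude strong acid, oxidants and forcing reduction late in the route, so the phenols must stay masked until a mild last step. The enabling feature is that upper C3 and C4 form a two-carbon bridge between lower C8, upper C2 (which carries O1 and ring B) and C4a of ring A. Read backwards, C3–C4 is a vinyl group on C8, C2 is an α-oxygenated benzylic radical, C4a is the carbon of an aryl halide, and O1–C2 is left to close by ionising a benzylic ether.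

## Retrosynthesis

**16 to 15.** The eight O–benzyl bonds are cut last. A single protecting group for the seven phenols and the 3-hydroxyl keeps the protected series uniform and leaves by neutral hydrogenolysis. Methyl ethers would need boron halides, which open the benzylic C2–O1 ethers, and esters would deactivate ring D towards the bromination needed earlier. Compound 15 is no simpler in skeleton than 16 but is stable to air and chromatography. The forward step must cleave eight benzyl ethers and spare the two ring benzylic C–O bonds.

**15 to 13 (through 14).** The O1–C2 bond of ring C is cut, which turns C2 into a benzylic methyl ether and O1 into a protected ring A phenol. The neighbouring cut, C4–C8 by attack of ring D on a flavan-4-yl cation, would leave C4 to be set by C2 and would raise a C6/C8 regiochemistry question. Cutting O1–C2 lets C4 be set first by a catalyst and then used to set C2. Compound 13 has lost ring C and needs no defined C2. The forward closure must ionise only the upper benzylic ether, find only one free phenol (hence an acetal on that oxygen and benzyl ethers elsewhere), and end at the cis isomer.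

**13 to 5, 8 and 12.** The two bonds to the C3–C4 unit, C2–C3 and C4–C4a, are cut together. A stepwise build through a chalcone, a conjugate arylation and a reduction would cost three or four more steps and a carbonyl at C2 that has to be taken down again. Against the C4–C8 cut, the position on ring D is already fixed by the substituent on C8. The precursors are far simpler: vinylarene 5 carries only the two stereocentres of the natural lower unit, and aryl bromide 8 and racemic trifluoroborate 12 carry none. The forward reaction must form the radical from 12 only, add it to the CH2 end of the vinyl group before nickel intercepts it, and arylate the hindered C4 radical under ligand control.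

**5 to 4, 3, 2 and 1.** The C8–vinyl bond is cut to bromide 4 (cross-coupling), the C8–Br bond to arene 3 (electrophilic bromination), and the six benzyl ethers in two stages through 2 back to (−)-epigallocatechin 1. Taking the lower unit whole from the chiral pool supplies rings D, E and F and both lower stereocentres. The forward demands are benzylation without base-induced epimerisation at C2, and bromination at C8 in preference to C6 and ring E.

**8 to 7 and 6.** The acetal O–C bond and then the benzyl O–C bond are cut back to 4-bromoresorcinol 6. The oxygen ortho to bromine becomes O1 and must be the only one that mild acid frees, so the two oxygens get different groups. The forward demand is mono-benzylation of 6 at the hydroxyl para to bromine.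

**12 to 11, 10 and 9.** The O–methyl bond is cut, then the C–B bond, back to aldehyde 9 through diboration adduct 10. A C–B bond is preferred to a C–H bond as radical source. Hydrogen abstraction could not tell the wanted benzylic position from the benzylic C–H bonds of the protecting groups, whereas one-electron oxidation selects the borate alone. The forward steps must keep the α-oxygenated benzylic C–B bond intact.

## Roads not taken

**Alternative 1:** Ring D itself is cut, at lower C8–C8a and C6–C7. Heating the flavan-4-yl siloxyalkyne A1 with the 3-benzyloxy-2-cinnamylcyclobutenone A2 would open A2 to a vinylketene, add it to the alkyne and, after 4π opening and 6π closure (Danheiser benzannulation), give phenol A3.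
- Merits: the reaction type is known and needs no catalyst. The point of attachment on ring D is fixed by construction, the free hydroxyl appears exactly where O1 of ring F belongs, and the silyl ether marks O7. In regiochemical certainty this road is better than the chosen one, which relies on C8-selective bromination.
- Weak points: A3 still lacks ring F and both lower stereocentres. These would have to come from the cinnamyl chain by asymmetric dihydroxylation, ring closure and inversion at C3 to reach the 2,3-cis pattern, which is several steps on a large intermediate. A1 needs the C4 stereocentre set beforehand next to a sensitive ynol ether, and A2 is a multistep piece.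
- Comparison: the chosen plan takes rings D, E and F and two stereocentres from compound 1 in four routine steps, and makes C4 in the same step that joins the halves. It pays for this with a key step that has no direct precedent.

**Alternative 2:** The C2=C3 bond of a 2-aryl-4H-chromene is cut. The titanium ethylidene from TiCl4, Zn, PbCl2, TMEDA and CH3CHBr2 would exchange with the vinyl group of aryl ester A4 and olefinate the ester carbonyl, closing ring C as chromene A5.
- Merits: olefinic ester cyclisation is an established reaction class. C2 would then be set kinetically by hydrogenation from the face opposite the C4 aryl group, and that hydrogenation could be merged with debenzylation. In control of C2 and in length of the endgame this road is better than the chosen one, which relies on an equilibrating cationic closure and two final steps.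
- Weak points: A4 already contains the C4 stereocentre, so the hardest problem (a diarylmethine on the hindered ring D) is only moved to an earlier, separate asymmetric step. The ester must be formed and kept on a crowded phenol. The titanium reagent is used in large excess on a substrate with eight benzyl ethers. The C4–H of A5 is doubly benzylic and allylic to the enol ether, so a hydrogen shift to the conjugated 2H-chromene would erase C4.
- Comparison: the chosen plan forms both C–C bonds and C4 in one convergent step from three short-sequence pieces. Against the safer C2 control of this road it sets the thermodynamic preference for the cis flavan.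

**Alternative 3:** Lower C4–C4a is cut. Sc(OTf)3 would activate the terminal epoxide of A6 and ring D would attack the CH2 carbon, closing ring F and releasing the 3-hydroxyl in A7.
- Merits: a Lewis-acid epoxide–arene closure is a known reaction type. Only one position ortho to the ether oxygen is open, so the regiochemistry on ring D is unambiguous. The 3-hydroxyl arrives unprotected.
- Weak points: the lower stereocentres must be made by asymmetric synthesis and carried through etherification of a hindered phenol at an ionisable trialkoxybenzylic carbon. The same benzylic aryl ether can ionise under the Lewis acid. Attack at the inner epoxide carbon, which closes a five-membered ring, competes. The upper 4-arylflavan must exist beforehand, so C4 again needs its own solution.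
- Comparison: as a key step this is the more conservative choice. The chosen plan sets against it the chiral-pool lower unit and the fact that C4 and the interflavan framework are made together.

Key step: step 9

Assumption: the stereodescriptors are read from the structure as upper (2S,4S) and lower (2R,3R). Which antipode of the chiral ligand in step 9 delivers 4S cannot be predicted and is to be settled by trying both.

## Route

Step 1
Reactants: 1 (−)-epigallocatechin
Product: 2 5,7,3',4',5'-penta-O-benzyl-(−)-epigallocatechin [(2R,3R)-5,7-bis(benzyloxy)-2-(3,4,5-tris(benzyloxy)phenyl)chroman-3-ol]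
Conditions: BnBr, K2CO3, DMF, −10 °C → rt, argon
Reagents that add atoms: benzyl bromide, BrCc1ccccc1
Why: Williamson etherification of the five phenols; K2CO3 does not deprotonate the secondary 3-hydroxyl, and low temperature under argon limits the base-induced ring opening that would epimerise C2, so both stereocentres of 1 are kept.

Step 2
Reactants: 2 penta-O-benzylepigallocatechin
Product: 3 3,5,7,3',4',5'-hexa-O-benzyl-(−)-epigallocatechin [(2R,3R)-3,5,7-tris(benzyloxy)-2-(3,4,5-tris(benzyloxy)phenyl)chromane]
Conditions: NaH, BnBr, DMF, 0 °C → rt
Reagents that add atoms: benzyl bromide, BrCc1ccccc1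
Why: Williamson etherification of the remaining secondary alcohol after deprotonation with NaH; no stereocentre is touched.

Step 3
Reactants: 3 hexa-O-benzylepigallocatechin
Product: 4 8-bromo-hexa-O-benzylepigallocatechin [(2R,3R)-3,5,7-tris(benzyloxy)-8-bromo-2-(3,4,5-tris(benzyloxy)phenyl)chromane]
Conditions: NBS, CH2Cl2, −78 → −40 °C
Reagents that add atoms: N-bromosuccinimide, O=C1CCC(=O)N1Br
Why: Electrophilic aromatic bromination; ring D is activated by three oxygens, and C8 (ortho to O1 and to the 7-benzyloxy group) is the position that reacts first in 5,7-di-O-alkylated flavans, ahead of C6 and of ring E.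

Step 4
Reactants: 4 8-bromo-hexa-O-benzylepigallocatechin
Product: 5 8-vinyl-hexa-O-benzylepigallocatechin [(2R,3R)-3,5,7-tris(benzyloxy)-8-ethenyl-2-(3,4,5-tris(benzyloxy)phenyl)chromane]
Conditions: CH2=CHBpin, Pd(OAc)2 (cat.), SPhos, K3PO4, dioxane/H2O, 80 °C
Reagents that add atoms: 4,4,5,5-tetramethyl-2-vinyl-1,3,2-dioxaborolane, C=CB1OC(C)(C)C(C)(C)O1
Why: Suzuki–Miyaura coupling; the bulky electron-rich biarylphosphine lets zerovalent palladium insert into the hindered, electron-rich C8–Br bond, and the benzyl ethers and stereocentres are inert.

Step 5
Reactants: 6 4-bromoresorcinol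
Product: 7 5-(benzyloxy)-2-bromophenol
Conditions: BnBr (1 equiv), K2CO3, acetone, rt
Reagents that add atoms: benzyl bromide, BrCc1ccccc1
Why: Williamson mono-etherification; the hydroxyl para to bromine is the less hindered and gives the more nucleophilic phenoxide, so one equivalent of benzyl bromide should favour it, and the regioisomer and bis-ether are removed by chromatography.

Step 6
Reactants: 7 5-(benzyloxy)-2-bromophenol
Product: 8 4-(benzyloxy)-1-bromo-2-(methoxymethoxy)benzene
Conditions: MOMCl, i-Pr2NEt, CH2Cl2, 0 °C → rt
Reagents that add atoms: chloromethyl methyl ether, COCCl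
Why: Acetal formation on the phenol under amine base; the methoxymethyl ether marks the oxygen that becomes O1 and is the only protecting group in the later intermediates that mild acid removes.

Step 7
Reactants: 9 4-(benzyloxy)benzaldehyde
Product: 11 potassium {[4-(benzyloxy)phenyl](hydroxy)methyl}trifluoroborate (racemic), via diboration adduct 10 (not isolated)
Conditions: B2pin2, (ICy)CuCl (cat., ICy = 1,3-dicyclohexylimidazol-2-ylidene), NaOt-Bu (cat.), toluene, rt; then KHF2, MeOH/H2O, 0 °C → rt
Reagents that add atoms: bis(pinacolato)diboron, CC1(C)OB(OC1(C)C)B1OC(C)(C)C(C)(C)O1; potassium hydrogen difluoride, [K+].F[H-]F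
Why: Copper-catalysed diboration of the aldehyde C=O (insertion into a copper–boron bond, then exchange with B2pin2) gives 10; KHF2 turns the C-boryl group into the trifluoroborate and frees the hydroxyl. The new centre is racemic, which does not matter because it later becomes a radical.

Step 8
Reactants: 11 potassium {[4-(benzyloxy)phenyl](hydroxy)methyl}trifluoroborate
Product: 12 potassium {[4-(benzyloxy)phenyl](methoxy)methyl}trifluoroborate (racemic)
Conditions: KH, MeI, THF/DMF, 0 °C → rt
Reagents that add atoms: iodomethane, CI
Why: Williamson O-methylation of the potassium alkoxide; the tetracoordinate boron is not electrophilic, so the C–B bond should survive the base.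

Step 9
Reactants: 5 8-vinyl-hexa-O-benzylepigallocatechin; 8 4-(benzyloxy)-1-bromo-2-(methoxymethoxy)benzene; 12 potassium {[4-(benzyloxy)phenyl](methoxy)methyl}trifluoroborate
Product: 13 (2R,3R)-3,5,7-tris(benzyloxy)-8-{(1S)-1-[4-(benzyloxy)-2-(methoxymethoxy)phenyl]-3-[4-(benzyloxy)phenyl]-3-methoxypropyl}-2-(3,4,5-tris(benzyloxy)phenyl)chromane (both epimers at the methoxy-bearing carbon)
Conditions: Ir[dF(CF3)ppy]2(dtbbpy)PF6 (2 mol %), NiBr2·glyme (10 mol %), chiral 4,4'-disubstituted 2,2'-bis(2-oxazoline) ligand (12 mol %), 2,6-lutidine, dioxane/DMA, blue LEDs, rt
Reagents that add atoms: none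
Why: Proposed new method: the photoexcited trivalent iridium complex should oxidise trifluoroborate 12 (made easier by the α-oxygen and the aryl group) to the α-methoxybenzyl radical, the BF3 set free being bound by 2,6-lutidine, and this radical adds to the unhindered CH2 end of the vinyl group of 5 to form C2–C3 and a benzylic radical at C4. Zerovalent nickel bearing the chiral bis(oxazoline) inserts into the C–Br bond of 8, the divalent arylnickel bromide takes up the C4 radical, reductive elimination from trivalent nickel forms C4–C4a, and the reduced iridium complex returns monovalent nickel to the zerovalent state. The closest known reaction type is the nickel/photoredox three-component 1,2-alkylarylation of alkenes with alkyltrifluoroborates and aryl bromides, together with ligand-controlled enantioselective arylation of benzylic radicals at nickel; what has not been shown is their combination with a stabilised α-oxybenzyl radical, an electron-rich styrene oxygenated at both ortho positions and a chiral substrate. No ring is closed. C4 (S) is to be set by the chiral ligand: capture of a benzylic radical by nickel is reversible, so the face is chosen in the reductive elimination, while the two stereocentres of the epigallocatechin part are five bonds away and should add only a small matched or mismatched bias. C2 forms without control and 13 is taken on as both C2 epimers. The step needs the radical from 12 to add to the alkene before nickel couples it directly with 8; the open CH2 terminus and the benzylic stabilisation of the adduct radical help, and so does running 5 as the limiting partner at high concentration with 8 and 12 in excess and nickel at low loading, so that direct coupling wastes only the two cheap components. Radical formation by electron transfer from the C–B bond alone keeps the benzylic C–H bonds of the benzyl ethers out of play, and the crowding around C4 disfavours addition of the adduct radical to a second molecule of 5.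

Step 10
Reactants: 13 the 1-methoxy-1,3,3-triarylpropane from step 9
Product: 15 octa-O-benzyl dimer [(2R,3R)-3,5,7-tris(benzyloxy)-8-{(2S,4S)-7-(benzyloxy)-2-[4-(benzyloxy)phenyl]chroman-4-yl}-2-(3,4,5-tris(benzyloxy)phenyl)chromane], via phenol methyl ether 14 (not isolated)
Conditions: methanolic HCl (cat.), MeOH/CH2Cl2, 0 °C → rt; then solvent exchange, CSA (cat.), CH2Cl2, rt
Reagents that add atoms: none
Why: Acetal methanolysis frees the ring A phenol (14); acid then ionises the upper benzylic methyl ether of either C2 epimer to the same 4-benzyloxybenzyl cation, and the phenol closes O1–C2 in a six-membered ring (intramolecular SN1 etherification). Ionisation is reversible and the chair-like closure places both aryl groups equatorial, so both epimers should converge on the 2,4-cis (2S,4S) flavan, with C4 directing C2; all other oxygens are ethers and cannot compete.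

Step 11
Reactants: 15 octa-O-benzyl dimer
Product: 16 target [(2R,3R)-8-[(2S,4S)-7-hydroxy-2-(4-hydroxyphenyl)chroman-4-yl]-2-(3,4,5-trihydroxyphenyl)chromane-3,5,7-triol]
Conditions: H2 (1 atm), Pd(OH)2/C, THF/MeOH, rt; filtration and concentration under argon
Reagents that add atoms: none
Why: Catalytic hydrogenolysis of the seven aryl benzyl ethers and the one alkyl benzyl ether; at atmospheric pressure and room temperature the benzylic C2–O1 bonds of both flavan rings are cleaved much more slowly than O-benzyl groups, and no stereocentre is affected.

## Compound list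

1 | (−)-epigallocatechin | Oc1cc(O)c2c(c1)O[C@H](c1cc(O)c(O)c(O)c1)[C@H](O)C2 | starting material
2 | 5,7,3',4',5'-penta-O-benzyl-(−)-epigallocatechin | c1c(OCc2ccccc2)cc(OCc2ccccc2)c2c1O[C@H](c1cc(OCc3ccccc3)c(OCc3ccccc3)c(OCc3ccccc3)c1)[C@H](O)C2 | intermediate
3 | 3,5,7,3',4',5'-hexa-O-benzyl-(−)-epigallocatechin | c1c(OCc2ccccc2)cc(OCc2ccccc2)c2c1O[C@H](c1cc(OCc3ccccc3)c(OCc3ccccc3)c(OCc3ccccc3)c1)[C@H](OCc1ccccc1)C2 | intermediate
4 | 8-bromo-hexa-O-benzylepigallocatechin | Brc1c(OCc2ccccc2)cc(OCc2ccccc2)c2c1O[C@H](c1cc(OCc3ccccc3)c(OCc3ccccc3)c(OCc3ccccc3)c1)[C@H](OCc1ccccc1)C2 | intermediate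
5 | 8-vinyl-hexa-O-benzylepigallocatechin | C=Cc1c(OCc2ccccc2)cc(OCc2ccccc2)c2c1O[C@H](c1cc(OCc3ccccc3)c(OCc3ccccc3)c(OCc3ccccc3)c1)[C@H](OCc1ccccc1)C2 | intermediate
6 | 4-bromoresorcinol | Oc1ccc(Br)c(O)c1 | starting material
7 | 5-(benzyloxy)-2-bromophenol | Oc1cc(OCc2ccccc2)ccc1Br | intermediate
8 | 4-(benzyloxy)-1-bromo-2-(methoxymethoxy)benzene | COCOc1cc(OCc2ccccc2)ccc1Br | intermediate
9 | 4-(benzyloxy)benzaldehyde | O=Cc1ccc(OCc2ccccc2)cc1 | starting material
10 | diboration adduct, 2-{[4-(benzyloxy)phenyl][(pinacolatoboryl)oxy]methyl}-4,4,5,5-tetramethyl-1,3,2-dioxaborolane, racemic | CC1(C)OB(OC(c2ccc(OCc3ccccc3)cc2)B2OC(C)(C)C(C)(C)O2)OC1(C)C | intermediate (not isolated)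
11 | potassium {[4-(benzyloxy)phenyl](hydroxy)methyl}trifluoroborate, racemic | [K+].OC(c1ccc(OCc2ccccc2)cc1)[B-](F)(F)F | intermediate
12 | potassium {[4-(benzyloxy)phenyl](methoxy)methyl}trifluoroborate, racemic | [K+].COC(c1ccc(OCc2ccccc2)cc1)[B-](F)(F)F | intermediate
13 | 1-methoxy-1,3,3-triarylpropane with the triaryl-side methine S and both epimers at the methoxy carbon | COC(c1ccc(OCc2ccccc2)cc1)C[C@H](c1c(OCc2ccccc2)cc(OCc2ccccc2)c2c1O[C@H](c1cc(OCc3ccccc3)c(OCc3ccccc3)c(OCc3ccccc3)c1)[C@H](OCc1ccccc1)C2)c1ccc(OCc2ccccc2)cc1OCOC | intermediate
14 | phenol methyl ether, 13 without the methoxymethyl group | COC(c1ccc(OCc2ccccc2)cc1)C[C@H](c1c(OCc2ccccc2)cc(OCc2ccccc2)c2c1O[C@H](c1cc(OCc3ccccc3)c(OCc3ccccc3)c(OCc3ccccc3)c1)[C@H](OCc1ccccc1)C2)c1ccc(OCc2ccccc2)cc1O | intermediate (not isolated)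
15 | octa-O-benzyl dimer, upper (2S,4S), lower (2R,3R) | c1ccccc1COc1ccc([C@@H]2C[C@H](c3c(OCc5ccccc5)cc(OCc5ccccc5)c4c3O[C@H](c3cc(OCc5ccccc5)c(OCc5ccccc5)c(OCc5ccccc5)c3)[C@H](OCc3ccccc3)C4)c3ccc(OCc5ccccc5)cc3O2)cc1 | intermediate
16 | target, (2R,3R)-8-[(2S,4S)-7-hydroxy-2-(4-hydroxyphenyl)chroman-4-yl]-2-(3,4,5-trihydroxyphenyl)chromane-3,5,7-triol | Oc1ccc([C@@H]2C[C@H](c3c(O)cc(O)c4c3O[C@H](c3cc(O)c(O)c(O)c3)[C@H](O)C4)c3ccc(O)cc3O2)cc1 | target

## Step count and risk

Total: 11 steps. Longest linear sequence: 7 steps (1, 2, 3, 4, 9, 10, 11).

**Step 9 (key step, new method).**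
- What may go wrong: direct nickel coupling of the α-methoxybenzyl radical with 8 may outrun its addition to the electron-rich vinyl group. Facial selection at the crowded C4 radical may be poor. The excited photocatalyst may be quenched by the polyalkoxyarenes.
- Fallback by known chemistry, from bromide 4 to 15: bromine–lithium exchange (n-BuLi, THF, −78 °C) and addition to the sodium phenoxide of commercial 4-(benzyloxy)-2-hydroxybenzaldehyde should give the ortho-hydroxybenzhydrol [4-(benzyloxy)-2-hydroxyphenyl](hexa-O-benzylepigallocatechin-8-yl)methanol F1. With a Brønsted acid F1 loses water to an ortho-quinone methide, which adds commercial 1-(benzyloxy)-4-ethenylbenzene in an inverse-demand hetero-Diels–Alder reaction to give the 2,4-cis-diarylchroman, rejoining the route at 15. Catalyst control at C4 is given up unless a chiral phosphoric acid imposes it, so the two cis diastereomers would have to be separated.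

**Step 10.**
- What may go wrong: the electrophile released from the methoxymethyl group may be captured by the free C6 position of ring D. Convergence of the two C2 epimers on the cis flavan may be incomplete. The 7-benzyloxy oxygen of ring D may close onto the cation with loss of benzyl.
- Fallback, from 7 to 14: silylation (TBSCl, imidazole) gives [5-(benzyloxy)-2-bromophenoxy](tert-butyl)dimethylsilane F2. Step 9 with F2 in place of 8 gives the silyl analogue of 13, F3. Bu4NF then frees the phenol, rejoining the route at 14, which is now isolated and cyclised with CSA in CH2Cl2 with no formaldehyde equivalent and no methanol present.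

**Step 7 (and with it step 8).**
- What may go wrong: boron may migrate from carbon to oxygen, or the electron-rich α-hydroxybenzyl boron species may protodeboronate, during the KHF2 treatment or on deprotonation in step 8.
- Fallback, from 9 to 13: bromoform and KOH in methanol convert the aldehyde in one step into 2-[4-(benzyloxy)phenyl]-2-methoxyacetic acid F4. Its caesium salt is oxidised by the same photocatalyst and loses CO2 to give the same radical, so it replaces 12 in step 9 and the route is rejoined at 13.

**Step 5.**
- What may go wrong: alkylation at the hydroxyl next to bromine, or at both hydroxyls, would lower the supply of 7.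
- Fallback, from 6 to 16: protecting both hydroxyls alike (MOMCl, i-Pr2NEt) gives 1-bromo-2,4-bis(methoxymethoxy)benzene F5 with no regiochemical question. Step 9 with F5 gives the bis-acetal analogue of 13, F6. The acid treatment of step 10 removes both acetals and closes ring C to the hepta-O-benzyl dimer with free upper 7-hydroxyl F7 (only the ortho phenol can reach C2). Hydrogenolysis as in step 11 rejoins the route at 16.

## Further compounds

F1 | step 9 | [4-(benzyloxy)-2-hydroxyphenyl][(2R,3R)-3,5,7-tris(benzyloxy)-2-(3,4,5-tris(benzyloxy)phenyl)chroman-8-yl]methanol, both carbinol epimers | OC(c1ccc(OCc2ccccc2)cc1O)c1c(OCc2ccccc2)cc(OCc2ccccc2)c2c1O[C@H](c1cc(OCc3ccccc3)c(OCc3ccccc3)c(OCc3ccccc3)c1)[C@H](OCc1ccccc1)C2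
F2 | step 10 | [5-(benzyloxy)-2-bromophenoxy](tert-butyl)dimethylsilane | CC(C)(C)[Si](C)(C)Oc1cc(OCc2ccccc2)ccc1Br
F3 | step 10 | analogue of 13 with a tert-butyldimethylsilyl ether in place of the methoxymethyl ether | COC(c1ccc(OCc2ccccc2)cc1)C[C@H](c1c(OCc2ccccc2)cc(OCc2ccccc2)c2c1O[C@H](c1cc(OCc3ccccc3)c(OCc3ccccc3)c(OCc3ccccc3)c1)[C@H](OCc1ccccc1)C2)c1ccc(OCc2ccccc2)cc1O[Si](C)(C)C(C)(C)C
F4 | step 7 | 2-[4-(benzyloxy)phenyl]-2-methoxyacetic acid, racemic | COC(C(=O)O)c1ccc(OCc2ccccc2)cc1
F5 | step 5 | 1-bromo-2,4-bis(methoxymethoxy)benzene | COCOc1ccc(Br)c(OCOC)c1
F6 | step 5 | analogue of 13 with methoxymethyl ethers on both ring A oxygens | COC(c1ccc(OCc2ccccc2)cc1)C[C@H](c1c(OCc2ccccc2)cc(OCc2ccccc2)c2c1O[C@H](c1cc(OCc3ccccc3)c(OCc3ccccc3)c(OCc3ccccc3)c1)[C@H](OCc1ccccc1)C2)c1ccc(OCOC)cc1OCOC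
F7 | step 5 | hepta-O-benzyl dimer with free upper 7-hydroxyl, upper (2S,4S), lower (2R,3R) | c1ccccc1COc1ccc([C@@H]2C[C@H](c3c(OCc5ccccc5)cc(OCc5ccccc5)c4c3O[C@H](c3cc(OCc5ccccc5)c(OCc5ccccc5)c(OCc5ccccc5)c3)[C@H](OCc3ccccc3)C4)c3ccc(O)cc3O2)cc1
A1 | alternative 1 | 2,4-cis flavan-4-yl siloxyalkyne, 7-(benzyloxy)-2-[4-(benzyloxy)phenyl]-4-[(triisopropylsilyloxy)ethynyl]chromane | c1ccccc1COc1ccc([C@@H]2C[C@H](C#CO[Si](C(C)C)(C(C)C)C(C)C)c3ccc(OCc4ccccc4)cc3O2)cc1
A2 | alternative 1 | 3-(benzyloxy)-2-[(E)-3-(3,4,5-tris(benzyloxy)phenyl)prop-2-enyl]cyclobut-2-en-1-one | O=C1CC(OCc2ccccc2)=C1C/C=C/c1cc(OCc2ccccc2)c(OCc2ccccc2)c(OCc2ccccc2)c1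
A3 | alternative 1 | flavan bearing at C4 a 2-hydroxy-6-(triisopropylsilyloxy)-4-(benzyloxy)-3-cinnamylphenyl ring | c4ccccc4COc1ccc([C@@H]2C[C@H](c5c(O[Si](C(C)C)(C(C)C)C(C)C)cc(OCc6ccccc6)c(C/C=C/c6cc(OCc7ccccc7)c(OCc7ccccc7)c(OCc7ccccc7)c6)c5O)c3ccc(OCc4ccccc4)cc3O2)cc1
A4 | alternative 2 | 5-(benzyloxy)-2-[1-(hexa-O-benzylepigallocatechin-8-yl)prop-2-enyl]phenyl 4-(benzyloxy)benzoate with the methine configured as in the target | C=C[C@H](c1c(OCc2ccccc2)cc(OCc2ccccc2)c2c1O[C@H](c1cc(OCc3ccccc3)c(OCc3ccccc3)c(OCc3ccccc3)c1)[C@H](OCc1ccccc1)C2)c1ccc(OCc2ccccc2)cc1OC(=O)c1ccc(OCc2ccccc2)cc1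
A5 | alternative 2 | 2,4-diaryl-4H-chromene with the C4 stereocentre set | c4ccccc4COc1ccc(C2=C[C@H](c5c(OCc6ccccc6)cc(OCc6ccccc6)c7c5O[C@H](c5cc(OCc6ccccc6)c(OCc6ccccc6)c(OCc6ccccc6)c5)[C@H](OCc5ccccc5)C7)c3ccc(OCc4ccccc4)cc3O2)cc1
A6 | alternative 3 | upper flavan carrying at C4 a 2,4-bis(benzyloxy)-6-[oxiranyl(3,4,5-tris(benzyloxy)phenyl)methoxy]phenyl ring | c4ccccc4COc1ccc([C@@H]2C[C@H](c5c(OCc6ccccc6)cc(OCc6ccccc6)cc5O[C@H](c5cc(OCc6ccccc6)c(OCc6ccccc6)c(OCc6ccccc6)c5)[C@H]5CO5)c3ccc(OCc4ccccc4)cc3O2)cc1
A7 | alternative 3 | hepta-O-benzyl target with free lower 3-hydroxyl | c4ccccc4COc1ccc([C@@H]2C[C@H](c5c(OCc6ccccc6)cc(OCc6ccccc6)c7c5O[C@H](c5cc(OCc6ccccc6)c(OCc6ccccc6)c(OCc6ccccc6)c5)[C@H](O)C7)c3ccc(OCc4ccccc4)cc3O2)cc1
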